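**Plan**

- Numbering: decalin C1–C10 with the ring B alkene C8=C9; side chain C11–C12–C13(CH2OH)=C14–C15=C16–butenolide.
- Cuts: (a) the C15=C16 alkene, into a C15 enal and a butenolide ylide; (b) the two C–O bonds at C15 and at the hydroxymethyl carbon, back to a 2-alkylbuta-1,3-diene, because C13 carries an oxygenated CH2 trans to C15 across C13=C14, which is the E-1,4-dioxygenated but-2-ene pattern that 1,4-addition to such a diene leaves; (c) C12–C13, to a C12 iodide and the Grignard reagent of chloroprene.
- Forward order: the trans-decalin is taken intact from (+)-sclareolide and no carbocycle is built; the chain grows by C12–C13 coupling, then the palladium 1,4-diacetoxylation, then the C15=C16 olefination; the butenolide ring is closed separately by Wittig–lactonisation of dihydroxyacetone.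
- Stereochemistry: C5 and C10 come from sclareolide and are never touched; 13E comes from the syn π-allylpalladium intermediate of the key step; 15E comes from the stabilised ylide.

Key step: step 5

Remark: Bc denotes the (4aS,8aS)-2,5,5,8a-tetramethyl-3,4,4a,5,6,7,8,8a-octahydronaphthalen-1-yl group, and 1,3-dihydroxyacetone is charged as its commercial dimer, which reacts as the monomer.

**Route**

Step 1
Reactants: 1 (+)-sclareolide
Product: 2 methyl 2-(Bc)acetate (C8=C9 methyl ester)
Conditions: H2SO4 (conc., cat.), MeOH, rt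
Reagents that add atoms: methanol, CO
Why: Acid-catalysed lactone methanolysis with E1 loss of the tertiary C8 oxygen (Fischer esterification coupled to dehydration) should give mainly the thermodynamically preferred tetrasubstituted C8=C9 alkene, with the minor trisubstituted and exocyclic isomers removed on AgNO3-doped silica, while C5 and C10 are not involved.

Step 2
Reactants: 2 methyl 2-(Bc)acetate
Product: 3 2-(Bc)ethan-1-ol
Conditions: LiAlH4, THF, 0 °C → rt; Fieser work-up
Reagents that add atoms: none
Why: LiAlH4 reduction of an unhindered methyl ester to the primary alcohol is routine, and the isolated tetrasubstituted alkene is inert to hydride.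

Step 3
Reactants: 3 2-(Bc)ethan-1-ol
Product: 4 2-(Bc)ethyl iodide
Conditions: I2, PPh3, imidazole, CH2Cl2, 0 °C → rt
Reagents that add atoms: iodine, II
Why: Appel-type iodination converts the primary alcohol into the iodide by SN2 displacement of the oxyphosphonium group without touching the ring alkene.

Step 4
Reactants: 4 2-(Bc)ethyl iodide; 5 chloroprene (2-chlorobuta-1,3-diene)
Product: 7 3-methylidene-5-(Bc)pent-1-ene (the 2-alkylbuta-1,3-diene), via buta-1,3-dien-2-ylmagnesium chloride 6 (not isolated)
Conditions: 5, Mg, ZnCl2 (cat.), THF, reflux; then 4, Li2CuCl4 (3 mol %), THF, 0 °C → rt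
Reagents that add atoms: none
Why: The dienyl Grignard reagent from chloroprene should couple with the primary iodide under Li2CuCl4 catalysis (Kochi-type copper-catalysed sp2–sp3 cross-coupling), a documented entry to 2-alkylbuta-1,3-dienes that leaves the ring alkene and both stereocentres alone.

Step 5
Reactants: 7 3-methylidene-5-(Bc)pent-1-ene
Product: 8 (2E)-2-[2-(Bc)ethyl]but-2-ene-1,4-diyl diacetate
Conditions: Pd(OAc)2 (5 mol %), p-benzoquinone (20 mol %), MnO2 (1.3 equiv), LiOAc (3 equiv), AcOH/pentane, 25 °C
Reagents that add atoms: acetic acid, CC(=O)O; lithium acetate, [Li+].CC(=O)[O-]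
Why: Divalent palladium from Pd(OAc)2 complexes the diene at its less substituted C14=C15 vinyl unit and acetate adds from outside at C15, giving a π-allylpalladium species that spans C14, C13 and the methylene on C13 and carries the C12 chain on its central carbon; quinone coordination then makes the allyl electrophilic enough for a second acetate to attack the unsubstituted methylene terminus, and the zerovalent palladium set free is reoxidised by the quinone, which MnO2 regenerates. The closest known reaction type is the palladium/benzoquinone 1,4-diacetoxylation of conjugated dienes, which is documented for 2-alkyl dienes of the isoprene type. No ring is closed and no stereocentre is created; the only new stereo-element is the C13=C14 geometry. It is set by the syn π-allyl, in which C15 lies on the side of the C12 chain and away from the free terminus, so attack at that terminus should deliver the E alkene with the two acetoxymethyl groups trans. The step needs 1,4- over 1,2-addition, E over Z, and diene over ring-alkene reactivity: the open CH2 terminus against the substituted C14 terminus should secure the first, the syn allyl in a chloride-free acetate medium the second, and the weak binding of the tetrasubstituted C8=C9 alkene the third. The two-phase medium and the low quinone concentration should hold back Diels–Alder capture of the diene, and any minor Z isomer would be removed by chromatography.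

Step 6
Reactants: 8 (2E)-2-[2-(Bc)ethyl]but-2-ene-1,4-diyl diacetate
Product: 9 (2E)-4-hydroxy-2-[2-(Bc)ethyl]but-2-en-1-yl acetate (C15 alcohol, acetate kept on the methylene at C13)
Conditions: Novozym 435 (immobilised Candida antarctica lipase B), n-BuOH (3 equiv), MTBE, 30 °C, stopped at the monoacetate
Reagents that add atoms: none
Why: Lipase-catalysed alcoholysis (enzymatic regioselective deacetylation) should remove the C15 acetate, which sits on an unbranched allylic CH2, faster than the acetate on the methylene attached to the fully substituted C13, since lipases discriminate primary esters by β-branching, and the trans arrangement of the two oxygens rules out acetyl migration.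

Step 7
Reactants: 9 (2E)-4-hydroxy-2-[2-(Bc)ethyl]but-2-en-1-yl acetate
Product: 10 (2E)-4-oxo-2-[2-(Bc)ethyl]but-2-en-1-yl acetate (C15 enal)
Conditions: MnO2 (activated, excess), CH2Cl2, rt
Reagents that add atoms: none
Why: Heterogeneous MnO2 oxidation is specific for allylic alcohols, should stop at the enal without affecting the acetate or the ring alkene, and its neutral conditions should preserve the C13=C14 geometry.

Step 8
Reactants: 11 1,3-dihydroxyacetone; 12 ethyl (triphenylphosphoranylidene)acetate
Product: 14 4-(hydroxymethyl)furan-2(5H)-one, via ethyl 4-hydroxy-3-(hydroxymethyl)but-2-enoate 13 (not isolated)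
Conditions: CH2Cl2, rt
Reagents that add atoms: none
Why: Wittig olefination of the symmetrical ketone with the stabilised ester ylide places a hydroxymethyl group cis to the ester whichever way the alkene forms, so lactonisation with loss of ethanol should follow spontaneously (Wittig–lactonisation).

Step 9
Reactants: 14 4-(hydroxymethyl)furan-2(5H)-one
Product: 15 4-(bromomethyl)furan-2(5H)-one
Conditions: CBr4, PPh3, CH2Cl2, 0 °C
Reagents that add atoms: carbon tetrabromide, BrC(Br)(Br)Br
Why: Appel bromination turns the primary allylic alcohol into the bromide by SN2 displacement under neutral conditions that the butenolide tolerates.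

Step 10
Reactants: 15 4-(bromomethyl)furan-2(5H)-one
Product: 16 [(5-oxo-2,5-dihydrofuran-3-yl)methyl]triphenylphosphonium bromide
Conditions: PPh3, toluene, rt → 50 °C
Reagents that add atoms: triphenylphosphine, c1ccc(cc1)P(c1ccccc1)c1ccccc1
Why: SN2 quaternisation of triphenylphosphine by the reactive allylic bromide should precipitate the phosphonium salt from toluene.

Step 11
Reactants: 10 (2E)-4-oxo-2-[2-(Bc)ethyl]but-2-en-1-yl acetate; 16 [(5-oxo-2,5-dihydrofuran-3-yl)methyl]triphenylphosphonium bromide
Product: 18 (2E,4E)-5-(5-oxo-2,5-dihydrofuran-3-yl)-2-[2-(Bc)ethyl]penta-2,4-dien-1-yl acetate (acetate of the target), via 4-[(triphenylphosphoranylidene)methyl]furan-2(5H)-one 17 (not isolated)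
Conditions: 16, KOt-Bu (0.95 equiv relative to 16), THF, 0 °C; then 10, 0 °C → rt
Reagents that add atoms: none
Why: Wittig olefination with a vinylogous-ester-stabilised ylide should form C15=C16 with the E geometry typical of stabilised ylides, and pre-forming the ylide with slightly less than one equivalent of base keeps free alkoxide away from the acetate and the enal, any Z isomer being removed by chromatography.

Step 12
Reactants: 18 (2E,4E)-5-(5-oxo-2,5-dihydrofuran-3-yl)-2-[2-(Bc)ethyl]penta-2,4-dien-1-yl acetate
Product: 19 4-[(1E,3E)-4-(hydroxymethyl)-6-(Bc)hexa-1,3-dien-1-yl]furan-2(5H)-one (target)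
Conditions: K2CO3 (0.2 equiv), MeOH, 0 °C; AcOH quench
Reagents that add atoms: none
Why: Carbonate-catalysed transesterification (Zemplén-type methanolysis) should cleave the unhindered primary allylic acetate at 0 °C faster than it affects the conjugated butenolide, whose ring would reclose on neutralisation if opened reversibly, and no stereo-element is touched.

**Compound list**

1 | (+)-sclareolide, (3aR,5aS,9aS,9bR)-3a,6,6,9a-tetramethyldecahydronaphtho[2,1-b]furan-2(1H)-one | C[C@]12CCCC([C@@H]1CC[C@@]3([C@@H]2CC(=O)O3)C)(C)C | starting material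
2 | methyl 2-[(4aS,8aS)-2,5,5,8a-tetramethyl-3,4,4a,5,6,7,8,8a-octahydronaphthalen-1-yl]acetate | CC1=C(CC(=O)OC)[C@@]2(C)CCCC(C)(C)[C@@H]2CC1 | intermediate
3 | 2-[(4aS,8aS)-2,5,5,8a-tetramethyl-3,4,4a,5,6,7,8,8a-octahydronaphthalen-1-yl]ethan-1-ol | CC1=C(CCO)[C@@]2(C)CCCC(C)(C)[C@@H]2CC1 | intermediate
4 | (4aS,8aS)-1-(2-iodoethyl)-2,5,5,8a-tetramethyl-3,4,4a,5,6,7,8,8a-octahydronaphthalene | CC1=C(CCI)[C@@]2(C)CCCC(C)(C)[C@@H]2CC1 | intermediate
5 | chloroprene (2-chlorobuta-1,3-diene) | C=CC(Cl)=C | starting material
6 | buta-1,3-dien-2-ylmagnesium chloride | C=CC(=C)[Mg]Cl | intermediate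
7 | (4aS,8aS)-2,5,5,8a-tetramethyl-1-(3-methylidenepent-4-en-1-yl)-3,4,4a,5,6,7,8,8a-octahydronaphthalene | CC1=C(CCC(=C)C=C)[C@@]2(C)CCCC(C)(C)[C@@H]2CC1 | intermediate
8 | (2E)-2-{2-[(4aS,8aS)-2,5,5,8a-tetramethyl-3,4,4a,5,6,7,8,8a-octahydronaphthalen-1-yl]ethyl}but-2-ene-1,4-diyl diacetate | CC1=C(CC/C(=C\COC(C)=O)COC(C)=O)[C@@]2(C)CCCC(C)(C)[C@@H]2CC1 | intermediate
9 | (2E)-4-hydroxy-2-{2-[(4aS,8aS)-2,5,5,8a-tetramethyl-3,4,4a,5,6,7,8,8a-octahydronaphthalen-1-yl]ethyl}but-2-en-1-yl acetate | CC1=C(CC/C(=C\CO)COC(C)=O)[C@@]2(C)CCCC(C)(C)[C@@H]2CC1 | intermediate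
10 | (2E)-4-oxo-2-{2-[(4aS,8aS)-2,5,5,8a-tetramethyl-3,4,4a,5,6,7,8,8a-octahydronaphthalen-1-yl]ethyl}but-2-en-1-yl acetate | CC1=C(CC/C(=C\C=O)COC(C)=O)[C@@]2(C)CCCC(C)(C)[C@@H]2CC1 | intermediate
11 | 1,3-dihydroxyacetone (charged as its dimer) | OCC(=O)CO | starting material
12 | ethyl (triphenylphosphoranylidene)acetate | CCOC(=O)C=P(c1ccccc1)(c1ccccc1)c1ccccc1 | starting material
13 | ethyl 4-hydroxy-3-(hydroxymethyl)but-2-enoate | CCOC(=O)C=C(CO)CO | intermediate
14 | 4-(hydroxymethyl)furan-2(5H)-one | O=C1C=C(CO)CO1 | intermediate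
15 | 4-(bromomethyl)furan-2(5H)-one | O=C1C=C(CBr)CO1 | intermediate
16 | [(5-oxo-2,5-dihydrofuran-3-yl)methyl]triphenylphosphonium bromide | O=C1C=C(C[P+](c2ccccc2)(c2ccccc2)c2ccccc2)CO1.[Br-] | intermediate
17 | 4-[(triphenylphosphoranylidene)methyl]furan-2(5H)-one | O=C1C=C(C=P(c2ccccc2)(c2ccccc2)c2ccccc2)CO1 | intermediate
18 | (2E,4E)-5-(5-oxo-2,5-dihydrofuran-3-yl)-2-{2-[(4aS,8aS)-2,5,5,8a-tetramethyl-3,4,4a,5,6,7,8,8a-octahydronaphthalen-1-yl]ethyl}penta-2,4-dien-1-yl acetate | CC1=C(CC/C(=C\C=C\C2=CC(=O)OC2)COC(C)=O)[C@@]2(C)CCCC(C)(C)[C@@H]2CC1 | intermediate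
19 | 4-[(1E,3E)-4-(hydroxymethyl)-6-[(4aS,8aS)-2,5,5,8a-tetramethyl-3,4,4a,5,6,7,8,8a-octahydronaphthalen-1-yl]hexa-1,3-dien-1-yl]furan-2(5H)-one | CC1=C(CC/C(=C\C=C\C2=CC(=O)OC2)CO)[C@@]2(C)CCCC(C)(C)[C@@H]2CC1 | target

**Step count and risks**

Total step count: 12. Longest linear sequence: 9 steps (steps 1–7, 11 and 12 from sclareolide); the butenolide arm takes 3 steps (8–10).

Steps most likely to fail:

1. Step 5. The alkene geometry may erode through the anti π-allyl isomer, acetate may add 1,2 instead of 1,4, or the diene may be consumed by Diels–Alder addition to the quinone. The fallback sets out from 4 and returns at 8. Magnesium insertion into iodide 4 in THF gives 2-(Bc)ethylmagnesium iodide F1. F1 is added, with CuI (copper monoiodide) as catalyst, to the bis-magnesium alkoxide of commercial but-2-yne-1,4-diol (pre-formed with i-PrMgCl). Alkoxide-directed anti-carbomagnesiation followed by NH4Cl quench gives (2E)-2-[2-(Bc)ethyl]but-2-ene-1,4-diol F2, whose E geometry is fixed by the trans addition. Ac2O/pyridine/DMAP then gives 8.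

2. Step 6. The enzyme may discriminate too weakly between the two primary allylic acetates, or deacetylation may run on to the diol. The fallback sets out from 8 and returns at 9. K2CO3/MeOH removes both acetates to give (2E)-2-[2-(Bc)ethyl]but-2-ene-1,4-diol F2, the diol already met in the first fallback. One equivalent of TBDPSCl with imidazole in CH2Cl2 at −40 °C should silylate the C15 hydroxyl preferentially, giving (2E)-4-[(tert-butyldiphenylsilyl)oxy]-2-[2-(Bc)ethyl]but-2-en-1-ol F3; the regioisomeric and bis-silyl ethers are separable and can be returned to F2 by desilylation. Ac2O/pyridine gives (2E)-4-[(tert-butyldiphenylsilyl)oxy]-2-[2-(Bc)ethyl]but-2-en-1-yl acetate F4. Buffered HF·pyridine in THF then removes the silyl group to give 9.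

3. Step 11. The olefination may give incomplete E-selectivity, or the γ-acetoxy enal may degrade under the basic conditions. The fallback sets out from 10 and returns at 18. Takai olefination of 10 (CrCl2, CHI3, THF, 0 °C) gives (2E,4E)-5-iodo-2-[2-(Bc)ethyl]penta-2,4-dien-1-yl acetate F5. Commercial 4-bromofuran-2(5H)-one is stannylated with hexabutylditin and Pd(PPh3)4 to give 4-(tributylstannyl)furan-2(5H)-one F6. Stille coupling of F5 with F6 (Pd2(dba)3, AsPh3, DMF, rt → 50 °C) forms the C16–butenolide bond with retention of the E geometry and gives 18.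

Further compounds
F1 | step 5 | 2-[(4aS,8aS)-2,5,5,8a-tetramethyl-3,4,4a,5,6,7,8,8a-octahydronaphthalen-1-yl]ethylmagnesium iodide | CC1=C(CC[Mg]I)[C@@]2(C)CCCC(C)(C)[C@@H]2CC1
F2 | step 5 | (2E)-2-{2-[(4aS,8aS)-2,5,5,8a-tetramethyl-3,4,4a,5,6,7,8,8a-octahydronaphthalen-1-yl]ethyl}but-2-ene-1,4-diol | CC1=C(CC/C(=C\CO)CO)[C@@]2(C)CCCC(C)(C)[C@@H]2CC1
F3 | step 6 | (2E)-4-[(tert-butyldiphenylsilyl)oxy]-2-{2-[(4aS,8aS)-2,5,5,8a-tetramethyl-3,4,4a,5,6,7,8,8a-octahydronaphthalen-1-yl]ethyl}but-2-en-1-ol | CC1=C(CC/C(=C\CO[Si](c3ccccc3)(c3ccccc3)C(C)(C)C)CO)[C@@]2(C)CCCC(C)(C)[C@@H]2CC1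
F4 | step 6 | (2E)-4-[(tert-butyldiphenylsilyl)oxy]-2-{2-[(4aS,8aS)-2,5,5,8a-tetramethyl-3,4,4a,5,6,7,8,8a-octahydronaphthalen-1-yl]ethyl}but-2-en-1-yl acetate | CC1=C(CC/C(=C\CO[Si](c3ccccc3)(c3ccccc3)C(C)(C)C)COC(C)=O)[C@@]2(C)CCCC(C)(C)[C@@H]2CC1
F5 | step 11 | (2E,4E)-5-iodo-2-{2-[(4aS,8aS)-2,5,5,8a-tetramethyl-3,4,4a,5,6,7,8,8a-octahydronaphthalen-1-yl]ethyl}penta-2,4-dien-1-yl acetate | CC1=C(CC/C(=C\C=C\I)COC(C)=O)[C@@]2(C)CCCC(C)(C)[C@@H]2CC1
F6 | step 11 | 4-(tributylstannyl)furan-2(5H)-one | CCCC[Sn](CCCC)(CCCC)C1=CC(=O)OC1
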